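Late times first: how much target can a flask hold once the nucleophile it can spend has been spent?

| setting | ochre | teal |
|---|---|---|
| electrophile | 0.10 M | 0.10 M |
| nucleophile | 0.100 M | 0.160 M |
| solid base | 0.300 M | 0.300 M |
| protic impurity | 0.0500 M | 0.0500 M |
| time | 40 min | 40 min |

    electrophile + nucleophile → acid set free + target (k1 = 1.2 /M/min)
    nucleophile + acid set free ⇌ protonated nucleophile, settled at all times (K2 = 190 /M)
    acid set free + free base ⇌ salt of the base, settled at all times (K3 = 3700 /M)
    electrophile ⇌ dormant form (K4 = 0.66, k4 = 0.027 /min)
    solid base ⇌ free base, rate k5*(cs5 - [free base]) while solid is left; crystals form when [free base] > cs5 (cs5 = 10 mM, k5 = 0.029 /min)
    nucleophile + protic impurity → quenched reagent (k6 = 12 /M/min)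

- part of the electrophile that has reacted at the end, ochre
- part of the electrophile that has reacted at the end, teal
- what raising the concentration of nucleophile from its lowest to its highest value here does to the part of the electrophile that has reacted (changes below 5 percentage points count as none) (it falls / no change / it rises)

- solid base is a solid; its amount is given per volume of the solution
- at the start none of the solid base is in solution
- what has gone from electrophile into another species counts as reacted, even if it can come back
- run time (ochre): 40 min

The protic impurity takes nucleophile one for one. That leaves 0.0500 M in ochre and 0.110 M in teal as working nucleophile, the charge of nucleophile less the charge of protic impurity. In ochre this is the limiting reagent.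

Each target spends one nucleophile and sets one acid free, and the fast acid steps are taken at balance. For a ceiling, the acid stays off the nucleophile, so target reaches 50.0% of the electrophile charged in ochre and the full charge in teal. For a floor, each acid takes a second nucleophile, except where dissolved base catches it first. Dissolution delivers at most 0.0116 M in the time, and that base binds acid more strongly than nucleophile does. Working nucleophile plus this base, shared between two, puts target at 30.8% in ochre and 60.8% in teal. This floor is an estimate and no strict bound: it counts that base as delivered whole and the working nucleophile as spent by the end, which is a fair assumption for ochre, where the half-life of electrophile by the coupling at the charges, 5.8 min, is short against 40 min.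

Uncoupled electrophile also balances with its dormant form, whose forward half-life of 26 min is shorter than the run. Taken at balance, 39.8% of it counts as reacted. The brackets become 58.3% to 69.9% for ochre, and 76.4% to the full charge for teal. They stand apart by 6.5 percentage points, so the part reacted rises.

The forecast, 60% for ochre and 77% for teal with the verdict it rises, rests on the view that “the released acid ties up most of what is left”, and both figures lie inside the brackets.

The simulation gives 60.9% for ochre and 78.8% for teal, and on raising the nucleophile it rises, by 18 points. Target stands at 35.8% in ochre, 5 points above its floor, and at 62.8% in teal, 2 points above its floor.

Neither flask has come to rest at 40 min, although the half-life of electrophile by the coupling in ochre has stretched to 150 min by then. After 400 min, ochre holds 50.0% target, matching its working nucleophile over the electrophile charged, and its nucleophile stands at 0%. Its part reacted has reached 69.9%, the ceiling. After the same time, teal holds 95.2% target, and its part reacted has reached 97.3%, with 2.72% of the electrophile still unbound.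

(Its constants stand for no real mixture; the flask was simulated.)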